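Atom numbering follows lignan usage: guaiacyl unit C1–C9, syringyl unit C1'–C9', syringylglycerol unit C1''–C9''. Ring A is C7–O–C9'–C8'–C8 and ring B is C7'–O–C9–C8–C8'.

## Analysis of the target

The target (24) is a sesquilignan: a 2,6-diaryl-3,7-dioxabicyclo[3.3.0]octane (furofuran) whose syringyl ring is etherified at its 4-oxygen by C8'' of a syringylglycerol unit. Rings A and B are cis-fused along C8–C8'. The core carries four contiguous stereocentres, (7R,8S,7'S,8'S): the guaiacyl group at C7 is exo (convex face, cis to H8) and the syringyl group at C7' is endo (concave face, cis to C9'), so the compound belongs to the epi series. The side chain adds two stereocentres, (7''R,8''R), threo, which are insulated from the core by the aryl ether and cannot be relayed from it. Sensitive groups are two free phenols and three benzylic C–O bonds para to oxygen donors (C7–O, C7'–O, C7''–OH); acid ionises these bonds and turns an endo aryl into the more stable exo one, and base can open them through quinone methides once the para phenol is free. The difficulty is that the endo aryl at C7' is the disfavoured arrangement, so it must be set kinetically and then shielded in every later acidic step, while two different aryl groups are placed on defined rings. The strategy rests on ring B: C7' is a benzylic carbon bonded to the ring oxygen and C8 is alpha to C7, which can be carried as a lactone carbonyl, so C7' and C8 are the donor and acceptor ends of the C8–C7' bond of an aryl cyclopropane fused to the ring A lactone, and the remaining O–C9 unit is formaldehyde. An aryl cyclopropane made from an (E)-alkene has the aryl trans to C9', so opening with inversion at C7' places it cis to C9', which is the endo position.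

## Retrosynthetic reasoning

**24 from 23.** The two phenols are masked as benzyl ethers in 23 and released last by hydrogenolysis. Benzyl is chosen because the benzylated aldehyde 2 is already an intermediate of the route and can be used a second time.

**23 from 22, and 22 from 20 and 2.** The side chain is cut at C7''–C8''. An auxiliary-controlled syn aldol of the boron enolate 21, formed from imide 20, with aldehyde 2 sets both side-chain stereocentres in one event, independent of the distant core; syn in the aldol sense is threo here. Reductive removal of the auxiliary from 22 then gives the 1,3-diol 23. Cutting here rather than at the O–C8'' bond avoids a substitution by a hindered 2,6-dimethoxyphenol at a stereocentre.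

**20 from 18 and 19.** The aryl ether bond is made at an achiral CH2 by alkylating the syringyl phenol of 18 with the chloroacetyl imide 19, which brings in the auxiliary at the same time.

**18 from 17 and 16.** The alkylation needs the syringyl phenol free and the guaiacyl phenol masked. This is the reverse of the pattern in 16, so the guaiacyl phenol is benzylated (17) and the pivalate is then removed (18).

**16 from 14 and 15.** The bond between C7 and the guaiacyl ring is cut. In the forward direction the C7 oxocarbenium ion generated from 14 is arylated by guaiacol 15 at the carbon para to its hydroxyl. The cut is placed here because the C7 aryl is exo, which is what attack on the convex face of the bicycle delivers. The syringyl ring must be electron-poor at this stage so that the endo C7'–O bond does not ionise, hence the aryl pivalate in 14.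

**14 from 13, 12 and 11.** These are adjustments only: lactone 11 is reduced to lactol 12, the benzyl ether is removed (13), and both hydroxyls are pivaloylated (14). The benzyl ether is needed earlier because the cyclopropane opening requires an electron-rich donor ring.

**11 from 9 and 10 (key disconnection).** Ring B is cut at C7'–O and C8–C9. What remains is the cyclopropane lactone 9 and formaldehyde 10. The forward reaction has to open the C8–C7' bond with inversion at C7' and close ring B through the C8 enolate. One ring, two bonds and the endo configuration are gained in a single step.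

**9 from 8.** The cyclopropane bonds C8–C7' and C8–C8' are cut. Intramolecular carbene addition of diazoacetate 8 to its own (E)-alkene forms the cyclopropane and the ring A lactone together, with a chiral catalyst setting the absolute configuration.

**8 from 6 (through 7), 5, 4, 2 with 3, and 1.** The diazoacetate is traced back to bromoacetate 6 and (E)-cinnamyl alcohol 5. Alcohol 5 comes from ester 4, which comes from aldehyde 2 and phosphonate 3, and 2 comes from syringaldehyde 1.

## Alternatives that were turned down

**Alternative 1:** Ring A would be built as a ketone by a Prins cyclisation followed by a pinacol shift. A strong Lewis acid would ionise a cyclic acetal to the C7 oxocarbenium ion, the alkene would attack through C8 in a chair-like arrangement, and migration of the C9' methylene to C8' would quench the cation and reveal the C7' aryl ketone. The product is the 2,3-trans 2-aryl-3-(silyloxymethyl)-4-aroyltetrahydrofuran A1.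
- For: the cascade is well precedented for 3-acyl tetrahydrofurans, both aryl groups are in place before the key step, and the chair fixes the trans C7/C8 relationship that becomes the exo guaiacyl group.
- Against: C8' in A1 is alpha to the ketone and undefined, and C7' is still a carbonyl. The endo syringyl centre would have to come from a diastereoselective ketone reduction with nothing in A1 to favour the required carbinol epimer. Ring B would then have to be closed with retention at C7', because a closure through the benzylic cation would give the exo aryl.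
- Comparison: A1 is stronger on precedent and on early introduction of both aryl groups. The chosen route offers instead an endo centre that follows from a stereospecific inversion and a C8' centre that is never epimerisable.

**Alternative 2:** Both rings would be closed in one photoredox step. Oxidation of an alkoxyacetic acid would release CO2 and give the C9 radical, which would add 5-exo to C8 of a styrene (ring B). The resulting C7 benzylic radical would be oxidised to the cation and captured by the C9' hydroxyl (ring A). The product A2 is identical with compound 17 of the chosen route.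
- For: step economy at the core is clearly better, since A2 reaches in one step what the chosen route reaches only at step 12, and the same endgame would follow.
- Against: C8 would be set in a radical 5-exo closure with an early transition state, where cis/trans selectivity at the new ring bond is usually modest, and only the cis isomer can close ring A. The open-chain precursor needs its own stereocontrolled synthesis of the C7'/C8' pair. The electron-rich trialkoxyarenes also compete with the carboxylate for the photo-oxidant.
- Comparison: alternative 2 wins on step count. The chosen route offers stereochemical outcomes that are enforced by mechanism (inversion at C7', cis fusion by the tether, convex-face arylation) and not left to modest kinetic preferences.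

**Alternative 3:** Ring B would be closed at C8'–C7' by carbenoid C–H insertion. A dirhodium tetracarboxylate would convert a diazo group at C8' of a trans-disubstituted lactone into a carbenoid that inserts into the benzylic C–H bond of the syringylmethyl ether on C9. The product is the C9' lactone A3 with endo syringyl and exo guaiacyl groups.
- For: 1,5-insertion into an ether-activated benzylic C–H bond is a known way to 2,3-cis (endo-aryl) furofuranones, and both aryl groups are in place. On precedent for the endo centre this alternative is at least as strong as the chosen key step, which has none.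
- Against: the diazo lactone needs an enantiopure trans lactone and a diazo transfer to a simple lactone through an activation and deacylation sequence. The carbenoid faces competing sites (methoxy C–H bonds, ether oxygens, electron-rich rings). After A3 the C9' carbonyl must still be removed through a diol and a second closure at the benzylic C7.
- Comparison: the chosen route offers a shorter, catalytic asymmetric entry to its key substrate (six steps from 1) and an endo configuration that derives from alkene geometry and does not depend on selection among C–H bonds. It pays for this with a late introduction of the guaiacyl ring.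

Key step: step 7

## Assumptions

- Rh2(4S-MPPIM)4 is taken to give the (1R,5S,6S) antipode of 9; if the sense of induction proves opposite, Rh2(4R-MPPIM)4 is used.
- Compounds 12, 13 and 14 are mixtures of C7 epimers and are drawn without configuration at C7; this is of no consequence because C7 becomes planar in step 11.
- Formaldehyde 10 is used as the anhydrous monomer, obtained by cracking commercial paraformaldehyde.
- Imide 19 is taken as purchased.

## Route

Step 1
Reactants: 1 syringaldehyde
Product: 2 4-(benzyloxy)-3,5-dimethoxybenzaldehyde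
Conditions: BnBr, K2CO3, DMF, 60 °C
Reagents that add atoms: benzyl bromide, BrCc1ccccc1
Why: Williamson etherification of the phenoxide; the benzyl ether keeps the ring electron-rich for the cyclopropane opening, and 2 also serves as the aldehyde of step 15.

Step 2
Reactants: 2 4-(benzyloxy)-3,5-dimethoxybenzaldehyde; 3 triethyl phosphonoacetate
Product: 4 ethyl (E)-3-[4-(benzyloxy)-3,5-dimethoxyphenyl]prop-2-enoate
Conditions: NaH, THF, 0 °C to rt
Reagents that add atoms: none
Why: Horner–Wadsworth–Emmons olefination; the stabilised phosphonate anion should give the (E)-alkene, which later fixes the trans relationship of aryl and C9' on the cyclopropane.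

Step 3
Reactants: 4 ethyl (E)-3-[4-(benzyloxy)-3,5-dimethoxyphenyl]prop-2-enoate
Product: 5 (E)-3-[4-(benzyloxy)-3,5-dimethoxyphenyl]prop-2-en-1-ol
Conditions: iBu2AlH (2.2 equiv), CH2Cl2, −78 °C; aq. potassium sodium tartrate
Reagents that add atoms: none
Why: 1,2-reduction of the enoate by iBu2AlH at low temperature should give the allylic alcohol without touching the alkene or the benzyl ether.

Step 4
Reactants: 5 (E)-3-[4-(benzyloxy)-3,5-dimethoxyphenyl]prop-2-en-1-ol
Product: 6 (E)-3-[4-(benzyloxy)-3,5-dimethoxyphenyl]prop-2-en-1-yl bromoacetate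
Conditions: BrCH2COBr, NaHCO3, MeCN, 0 °C
Reagents that add atoms: bromoacetyl bromide, BrCC(Br)=O
Why: O-acylation by the acid bromide; the NaHCO3 buffer removes HBr so that the electron-rich cinnamyl ester is not ionised.

Step 5
Reactants: 6 (E)-3-[4-(benzyloxy)-3,5-dimethoxyphenyl]prop-2-en-1-yl bromoacetate
Product: 8 (E)-3-[4-(benzyloxy)-3,5-dimethoxyphenyl]prop-2-en-1-yl diazoacetate, via ditosylhydrazinoacetate 7 (not isolated)
Conditions: TsNHNHTs, DBU, THF, 0 °C
Reagents that add atoms: N,N'-bis(4-methylphenylsulfonyl)hydrazine, Cc1ccc(cc1)S(=O)(=O)NNS(=O)(=O)c1ccc(C)cc1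
Why: Fukuyama diazoacetate synthesis; N-alkylation of the ditosylhydrazine anion by the bromoacetate gives 7, and DBU then expels two sulfinates to leave the diazo group.

Step 6
Reactants: 8 (E)-3-[4-(benzyloxy)-3,5-dimethoxyphenyl]prop-2-en-1-yl diazoacetate
Product: 9 (1R,5S,6S)-6-[4-(benzyloxy)-3,5-dimethoxyphenyl]-3-oxabicyclo[3.1.0]hexan-2-one (aryl exo)
Conditions: Rh2(4S-MPPIM)4 (1 mol%), CH2Cl2, reflux, slow addition of 8
Reagents that add atoms: none
Why: Enantioselective intramolecular carbenoid cyclopropanation with a chiral dirhodium carboxamidate, a catalyst class suited to trans-disubstituted allylic diazoacetates. Addition to the (E)-alkene is stereospecific, so the aryl group is exo (trans to C9'), and the catalyst selects the alkene face and thereby the absolute configuration of C8, C8' and C7'.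

Step 7
Reactants: 9 (1R,5S,6S)-6-[4-(benzyloxy)-3,5-dimethoxyphenyl]-3-oxabicyclo[3.1.0]hexan-2-one; 10 formaldehyde
Product: 11 (1S,5S,6S)-6-[4-(benzyloxy)-3,5-dimethoxyphenyl]-3,7-dioxabicyclo[3.3.0]octan-2-one (C7 lactone; aryl endo; lignan descriptors 8S,7'S,8'S)
Conditions: Sn(OTf)2 (20 mol%), 10 (5 equiv, monomer in CH2Cl2), 4 Å MS, CH2Cl2, −40 to 0 °C
Reagents that add atoms: none
Why: Proposed new method: Sn(OTf)2 held on the lactone carbonyl of 9 draws electron density out of the C8–C7' sigma bond, the only cyclopropane bond that joins the carbonyl-bearing carbon to the aryl-bearing carbon and the one that overlaps with the carbonyl pi* orbital (the ring-fusion bond C8–C8' lies in the lactone plane), and the oxygen of 10 displaces at C7' from the side opposite to C8. The result is a tin lactone enolate at C8 tethered through C8'–C7'–O to an oxocarbenium carbon (C9), and the enolate carbon adds to C9 in an intramolecular aldol step. The closest known reaction is the Sn(OTf)2-catalysed annulation of 2-arylcyclopropane-1,1-diesters with aldehydes to tetrahydrofurans, which proceeds with inversion at the aryl-bearing carbon; a cyclopropane activated by a single lactone carbonyl, and formaldehyde as the partner, lie outside that scope. Ring B (C7', O, C9, C8, C8') is closed by the C8–C9 bond, formally a 5-(enolexo)-endo-trig attack on the oxocarbenium ion, the same topology as in the diester annulation and feasible because the electrophile is a cation. C7' is set by the backside trajectory: the aryl group, trans to C9' in 9, ends up cis to C9' (endo, 7'S). C8 passes through the planar enolate and is fixed again by the tether, which reaches only the face of C8 on which C7' sits, so the bicycle is cis-fused (8S); C8' is untouched. What has to be secured is stereospecificity: the displacement at C7' must remain concerted and stay ahead of dissociation into a free benzylic cation, which would erase the configuration. The 4-benzyloxy-3,5-dimethoxyphenyl donor and the strain of the fused cyclopropane are relied on to let one acceptor suffice with a mild Lewis acid at low temperature, where the ion pair stays tight; Hf(OTf)4 is the stronger alternative.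

Step 8
Reactants: 11 (1S,5S,6S)-6-[4-(benzyloxy)-3,5-dimethoxyphenyl]-3,7-dioxabicyclo[3.3.0]octan-2-one
Product: 12 (1S,5S,6S)-6-[4-(benzyloxy)-3,5-dimethoxyphenyl]-3,7-dioxabicyclo[3.3.0]octan-2-ol (C7 lactol; both epimers at the lactol carbon)
Conditions: iBu2AlH (1.1 equiv), CH2Cl2, −78 °C; aq. potassium sodium tartrate
Reagents that add atoms: none
Why: Partial reduction of a gamma-lactone; the tetrahedral aluminium hemiacetal is stable at −78 °C and should give the lactol on work-up.

Step 9
Reactants: 12 (1S,5S,6S)-6-[4-(benzyloxy)-3,5-dimethoxyphenyl]-3,7-dioxabicyclo[3.3.0]octan-2-ol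
Product: 13 (1S,5S,6S)-6-(4-hydroxy-3,5-dimethoxyphenyl)-3,7-dioxabicyclo[3.3.0]octan-2-ol
Conditions: H2 (1 atm), Pd/C, EtOAc, rt
Reagents that add atoms: none
Why: Hydrogenolysis of the aryl benzyl ether; under neutral conditions this ether should cleave well before the ring benzylic C7'–O bond, and the lactol is inert.

Step 10
Reactants: 13 (1S,5S,6S)-6-(4-hydroxy-3,5-dimethoxyphenyl)-3,7-dioxabicyclo[3.3.0]octan-2-ol
Product: 14 (1S,5S,6S)-6-[3,5-dimethoxy-4-(pivaloyloxy)phenyl]-3,7-dioxabicyclo[3.3.0]oct-2-yl pivalate (both epimers at the acetal carbon)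
Conditions: PivCl (3 equiv), Et3N, DMAP (cat.), CH2Cl2, 0 °C to rt
Reagents that add atoms: pivaloyl chloride, CC(C)(C)C(Cl)=O
Why: DMAP-catalysed acylation of the phenol and the lactol hydroxyl. The aryl pivalate removes the para-oxygen donation that would let the C7'–O bond ionise under acid, and the acetal pivalate is the leaving group for step 11.

Step 11
Reactants: 14 (1S,5S,6S)-6-[3,5-dimethoxy-4-(pivaloyloxy)phenyl]-3,7-dioxabicyclo[3.3.0]oct-2-yl pivalate; 15 guaiacol
Product: 16 (1S,2R,5S,6S)-2-(4-hydroxy-3-methoxyphenyl)-6-[3,5-dimethoxy-4-(pivaloyloxy)phenyl]-3,7-dioxabicyclo[3.3.0]octane (7R,8S,7'S,8'S; guaiacyl exo and syringyl endo)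
Conditions: 15 (3 equiv), BF3·OEt2 (0.3 equiv), 4 Å MS, CH2Cl2, −40 to 0 °C
Reagents that add atoms: none
Why: Friedel–Crafts C-arylation of a cyclic oxocarbenium ion, the reaction type known for furofuran lactols with phenols. BF3 ionises the acetal pivalate, and guaiacol should react through the carbon para to its hydroxyl (the most nucleophilic and least hindered position) on the convex face, away from ring B and its endo aryl, so the new aryl is exo (7R), which is also the more stable arrangement. Any O-aryl acetal formed first should re-ionise and drain into the C-aryl product.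

Step 12
Reactants: 16 (1S,2R,5S,6S)-2-(4-hydroxy-3-methoxyphenyl)-6-[3,5-dimethoxy-4-(pivaloyloxy)phenyl]-3,7-dioxabicyclo[3.3.0]octane
Product: 17 (1S,2R,5S,6S)-2-[4-(benzyloxy)-3-methoxyphenyl]-6-[3,5-dimethoxy-4-(pivaloyloxy)phenyl]-3,7-dioxabicyclo[3.3.0]octane
Conditions: BnBr, K2CO3, acetone, 50 °C
Reagents that add atoms: benzyl bromide, BrCc1ccccc1
Why: Williamson benzylation of the only free phenol; the hindered aryl pivalate should survive K2CO3 in an aprotic solvent.

Step 13
Reactants: 17 (1S,2R,5S,6S)-2-[4-(benzyloxy)-3-methoxyphenyl]-6-[3,5-dimethoxy-4-(pivaloyloxy)phenyl]-3,7-dioxabicyclo[3.3.0]octane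
Product: 18 (1S,2R,5S,6S)-2-[4-(benzyloxy)-3-methoxyphenyl]-6-(4-hydroxy-3,5-dimethoxyphenyl)-3,7-dioxabicyclo[3.3.0]octane
Conditions: iBu2AlH (2.5 equiv), CH2Cl2, −78 °C; aq. potassium sodium tartrate
Reagents that add atoms: none
Why: Reductive cleavage of the aryl ester at low temperature; this frees the syringyl phenol without warm alkoxide conditions that could open the C7'–O bond through a quinone methide.

Step 14
Reactants: 18 (1S,2R,5S,6S)-2-[4-(benzyloxy)-3-methoxyphenyl]-6-(4-hydroxy-3,5-dimethoxyphenyl)-3,7-dioxabicyclo[3.3.0]octane; 19 (4S)-4-benzyl-3-(chloroacetyl)oxazolidin-2-one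
Product: 20 N-(aryloxyacetyl)oxazolidinone: 18 alkylated on its phenolic oxygen by the CH2C(=O)-[(4S)-4-benzyl-2-oxooxazolidin-3-yl] group
Conditions: K2CO3, NaI (cat.), MeCN, rt
Reagents that add atoms: none
Why: SN2 O-alkylation of the 2,6-dimethoxyphenoxide by an alpha-halo imide, helped by iodide exchange in the flask; the ether bond is formed at an achiral CH2, so no stereocentre is at stake.

Step 15
Reactants: 20 N-(aryloxyacetyl)oxazolidinone; 2 4-(benzyloxy)-3,5-dimethoxybenzaldehyde
Product: 22 (4S)-4-benzyl-3-[(2S,3R)-2-(aryloxy)-3-[4-(benzyloxy)-3,5-dimethoxyphenyl]-3-hydroxypropanoyl]oxazolidin-2-one in which aryloxy is the phenoxy residue of 18, via dibutylboron Z-enolate 21 (not isolated)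
Conditions: iPr2NEt, Bu2BOTf (1.2 equiv), CH2Cl2, −78 to 0 °C; then 2, −78 to −20 °C; aq. NaH2PO4/Na2HPO4 (pH 7), MeOH, H2O2, 0 °C
Reagents that add atoms: dibutylboron triflate, CCCCB(CCCC)OS(=O)(=O)C(F)(F)F (its Bu2B unit is carried by 21 only)
Why: Evans syn aldol; the Z-boron enolate 21 should react through a closed chair transition state in which the aldehyde approaches the enolate face away from the benzyl group of the (S)-auxiliary. Both new centres, (2S,3R), are therefore set by the auxiliary, independently of the remote core; they correspond to the threo (7''R,8''R) arrangement after reduction.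

Step 16
Reactants: 22 (4S)-4-benzyl-3-[(2S,3R)-2-(aryloxy)-3-[4-(benzyloxy)-3,5-dimethoxyphenyl]-3-hydroxypropanoyl]oxazolidin-2-one
Product: 23 (1R,2R)-1-[4-(benzyloxy)-3,5-dimethoxyphenyl]-2-{4-[(1S,2S,5S,6R)-6-[4-(benzyloxy)-3-methoxyphenyl]-3,7-dioxabicyclo[3.3.0]oct-2-yl]-2,6-dimethoxyphenoxy}propane-1,3-diol
Conditions: LiBH4, THF, H2O (1 equiv), 0 °C
Reagents that add atoms: none
Why: Reductive cleavage of the N-acyl oxazolidinone at the exocyclic carbonyl gives the primary alcohol and releases the auxiliary; the mild hydride conditions should not trigger retro-aldol cleavage, and no stereocentre is touched.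

Step 17
Reactants: 23 (1R,2R)-1-[4-(benzyloxy)-3,5-dimethoxyphenyl]-2-{4-[(1S,2S,5S,6R)-6-[4-(benzyloxy)-3-methoxyphenyl]-3,7-dioxabicyclo[3.3.0]oct-2-yl]-2,6-dimethoxyphenoxy}propane-1,3-diol
Product: 24 (1R,2R)-1-(4-hydroxy-3,5-dimethoxyphenyl)-2-{4-[(1S,2S,5S,6R)-6-(4-hydroxy-3-methoxyphenyl)-3,7-dioxabicyclo[3.3.0]oct-2-yl]-2,6-dimethoxyphenoxy}propane-1,3-diol (target; 7R,8S,7'S,8'S,7''R,8''R)
Conditions: H2 (1 atm), Pd/C, EtOAc–EtOH, rt
Reagents that add atoms: none
Why: Hydrogenolysis of the two aryl benzyl ethers under neutral conditions, where benzylic alcohols and the ring benzylic ethers of lignans are normally kept; the reaction is to be stopped as soon as 23 is consumed.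

## Compound list

1 | syringaldehyde | COc1cc(C=O)cc(OC)c1O | starting material
2 | 4-(benzyloxy)-3,5-dimethoxybenzaldehyde | COc1cc(C=O)cc(OC)c1OCc1ccccc1 | intermediate
3 | triethyl phosphonoacetate | CCOC(=O)CP(=O)(OCC)OCC | starting material
4 | ethyl (E)-3-[4-(benzyloxy)-3,5-dimethoxyphenyl]prop-2-enoate | CCOC(=O)/C=C/c1cc(OC)c(OCc2ccccc2)c(OC)c1 | intermediate
5 | (E)-3-[4-(benzyloxy)-3,5-dimethoxyphenyl]prop-2-en-1-ol | OC/C=C/c1cc(OC)c(OCc2ccccc2)c(OC)c1 | intermediate
6 | (E)-3-[4-(benzyloxy)-3,5-dimethoxyphenyl]prop-2-en-1-yl bromoacetate | BrCC(=O)OC/C=C/c1cc(OC)c(OCc2ccccc2)c(OC)c1 | intermediate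
7 | (E)-3-[4-(benzyloxy)-3,5-dimethoxyphenyl]prop-2-en-1-yl [1,2-bis(4-methylphenylsulfonyl)hydrazin-1-yl]acetate | Cc1ccc(cc1)S(=O)(=O)NN(CC(=O)OC/C=C/c1cc(OC)c(OCc2ccccc2)c(OC)c1)S(=O)(=O)c1ccc(C)cc1 | intermediate (not isolated)
8 | (E)-3-[4-(benzyloxy)-3,5-dimethoxyphenyl]prop-2-en-1-yl diazoacetate | [N-]=[N+]=CC(=O)OC/C=C/c1cc(OC)c(OCc2ccccc2)c(OC)c1 | intermediate
9 | (1R,5S,6S)-6-[4-(benzyloxy)-3,5-dimethoxyphenyl]-3-oxabicyclo[3.1.0]hexan-2-one | O=C1OC[C@@H]2[C@H]1[C@H]2c1cc(OC)c(OCc3ccccc3)c(OC)c1 | intermediate
10 | formaldehyde | C=O | starting material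
11 | (1S,5S,6S)-6-[4-(benzyloxy)-3,5-dimethoxyphenyl]-3,7-dioxabicyclo[3.3.0]octan-2-one | O=C1OC[C@@H]2[C@H]1CO[C@@H]2c1cc(OC)c(OCc3ccccc3)c(OC)c1 | intermediate
12 | (1S,5S,6S)-6-[4-(benzyloxy)-3,5-dimethoxyphenyl]-3,7-dioxabicyclo[3.3.0]octan-2-ol, C7 epimers | OC1OC[C@@H]2[C@H]1CO[C@@H]2c1cc(OC)c(OCc3ccccc3)c(OC)c1 | intermediate
13 | (1S,5S,6S)-6-(4-hydroxy-3,5-dimethoxyphenyl)-3,7-dioxabicyclo[3.3.0]octan-2-ol, C7 epimers | OC1OC[C@@H]2[C@H]1CO[C@@H]2c1cc(OC)c(O)c(OC)c1 | intermediate
14 | (1S,5S,6S)-6-[3,5-dimethoxy-4-(pivaloyloxy)phenyl]-3,7-dioxabicyclo[3.3.0]oct-2-yl pivalate, C7 epimers | CC(C)(C)C(=O)OC1OC[C@@H]2[C@H]1CO[C@@H]2c1cc(OC)c(OC(=O)C(C)(C)C)c(OC)c1 | intermediate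
15 | guaiacol (2-methoxyphenol) | COc1ccccc1O | starting material
16 | (1S,2R,5S,6S)-2-(4-hydroxy-3-methoxyphenyl)-6-[3,5-dimethoxy-4-(pivaloyloxy)phenyl]-3,7-dioxabicyclo[3.3.0]octane | COc1cc([C@@H]2OC[C@@H]3[C@H]2CO[C@@H]3c2cc(OC)c(OC(=O)C(C)(C)C)c(OC)c2)ccc1O | intermediate
17 | (1S,2R,5S,6S)-2-[4-(benzyloxy)-3-methoxyphenyl]-6-[3,5-dimethoxy-4-(pivaloyloxy)phenyl]-3,7-dioxabicyclo[3.3.0]octane | COc1cc([C@@H]2OC[C@@H]3[C@H]2CO[C@@H]3c2cc(OC)c(OC(=O)C(C)(C)C)c(OC)c2)ccc1OCc1ccccc1 | intermediate
18 | (1S,2R,5S,6S)-2-[4-(benzyloxy)-3-methoxyphenyl]-6-(4-hydroxy-3,5-dimethoxyphenyl)-3,7-dioxabicyclo[3.3.0]octane | COc1cc([C@@H]2OC[C@@H]3[C@H]2CO[C@@H]3c2cc(OC)c(O)c(OC)c2)ccc1OCc1ccccc1 | intermediate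
19 | (4S)-4-benzyl-3-(chloroacetyl)oxazolidin-2-one | ClCC(=O)N1C(=O)OC[C@@H]1Cc1ccccc1 | starting material
20 | (4S)-4-benzyl-3-(aryloxyacetyl)oxazolidin-2-one, aryloxy = phenoxy residue of 18 | COc1cc([C@@H]2OC[C@@H]3[C@H]2CO[C@@H]3c2cc(OC)c(OCC(=O)N3C(=O)OC[C@@H]3Cc3ccccc3)c(OC)c2)ccc1OCc1ccccc1 | intermediate
21 | dibutylboron Z-enolate of 20 | COc1cc([C@@H]2OC[C@@H]3[C@H]2CO[C@@H]3c2cc(OC)c(O/C=C(\OB(CCCC)CCCC)N3C(=O)OC[C@@H]3Cc3ccccc3)c(OC)c2)ccc1OCc1ccccc1 | intermediate (not isolated)
22 | (4S)-4-benzyl-3-[(2S,3R)-2-(aryloxy)-3-[4-(benzyloxy)-3,5-dimethoxyphenyl]-3-hydroxypropanoyl]oxazolidin-2-one, aryloxy = phenoxy residue of 18 | COc1cc([C@@H]2OC[C@@H]3[C@H]2CO[C@@H]3c2cc(OC)c(O[C@H](C(=O)N3C(=O)OC[C@@H]3Cc3ccccc3)[C@H](O)c3cc(OC)c(OCc4ccccc4)c(OC)c3)c(OC)c2)ccc1OCc1ccccc1 | intermediate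
23 | di-O-benzyl ether of the target, (7R,8S,7'S,8'S,7''R,8''R) | COc1cc([C@@H]2OC[C@@H]3[C@H]2CO[C@@H]3c2cc(OC)c(O[C@H](CO)[C@H](O)c3cc(OC)c(OCc4ccccc4)c(OC)c3)c(OC)c2)ccc1OCc1ccccc1 | intermediate
24 | (1R,2R)-1-(4-hydroxy-3,5-dimethoxyphenyl)-2-{4-[(1S,2S,5S,6R)-6-(4-hydroxy-3-methoxyphenyl)-3,7-dioxabicyclo[3.3.0]oct-2-yl]-2,6-dimethoxyphenoxy}propane-1,3-diol | COc1cc([C@@H]2OC[C@@H]3[C@H]2CO[C@@H]3c2cc(OC)c(O[C@H](CO)[C@H](O)c3cc(OC)c(O)c(OC)c3)c(OC)c2)ccc1O | target

## Step count and least certain steps

Total: 17 steps. Longest linear sequence: 17 steps (1 to 24); aldehyde 2 is drawn from the main line a second time in step 15, and 3, 10, 15 and 19 are purchased.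

**Step 7 (key step, the one step beyond known chemistry).**
- Most likely failure: the single lactone acceptor may not activate the cyclopropane enough under a mild Lewis acid, and a stronger acid or higher temperature would let the ring open by ionisation to a free benzylic cation, with loss of stereospecificity at C7'. Oligomerisation of formaldehyde and hydroxymethylation of the electron-rich rings may also compete.
- Fallback: it sets out from 5 and returns at 11. Acylation of 5 with methyl malonyl chloride (pyridine, CH2Cl2) would give methyl (E)-3-[4-(benzyloxy)-3,5-dimethoxyphenyl]prop-2-en-1-yl malonate F1. Diazo transfer (4-acetamidobenzenesulfonyl azide, Et3N, MeCN) would give the diazomalonate F2. Intramolecular cyclopropanation with [Co(3,5-DitBu-ChenPhyrin)], a chiral amidoporphyrin complex of divalent cobalt of the type used for acceptor/acceptor allyl diazoacetates, would give methyl 6-exo-aryl-2-oxo-3-oxabicyclo[3.1.0]hexane-1-carboxylate F3, the 1-methoxycarbonyl analogue of 9, to be enriched by crystallisation if needed. F3 carries two geminal acceptors, so it belongs to the substrate class of the established Sn(OTf)2-catalysed aldehyde annulation, which with 10 should give the angular ester F4 with inversion at C7'. Krapcho demethoxycarbonylation (LiCl, wet DMSO, 140 °C) would then give 11, since the lactone enolate can be protonated only to the cis-fused bicycle.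

**Step 11.**
- Most likely failure: poor regioselectivity of the arylation (attack through the carbon ortho to the hydroxyl after O-arylation and migration, or through the carbon para to the methoxy group), and acid-induced epimerisation at C7' if the pivalate does not deactivate the syringyl ring enough.
- Fallback: it sets out from 14 and returns at 17, bypassing 16 and step 12. Potassium [4-(benzyloxy)-3-methoxyphenyl]trifluoroborate F5, made from the commercial boronic acid with KHF2, would be added to the oxocarbenium ion generated from 14 with BF3·OEt2 in MeCN at −20 °C. The C–C bond forms at the boron-bearing carbon, so the regiochemistry is fixed and no free phenol is present; convex-face attack should give 17 directly.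

**Step 15.**
- Most likely failure: opening or epimerisation of the benzylic ethers by the Lewis-acidic boron triflate, slow enolisation or addition because of the hindered 2,6-dimethoxyaryloxy group, and retro-aldol cleavage on work-up.
- Fallback: it sets out from 18 and returns at 23, bypassing steps 14 to 16. Roskamp homologation of 2 (ethyl diazoacetate, SnCl2 cat.) would give ethyl 3-[4-(benzyloxy)-3,5-dimethoxyphenyl]-3-oxopropanoate F6, and chlorination (SO2Cl2) would give the 2-chloro keto ester F7. Alkylation of 18 with F7 (K2CO3, acetone) would give the alpha-aryloxy beta-keto ester F8 as a labile mixture at C8''. Transfer hydrogenation under dynamic kinetic resolution with RuCl(p-cymene)[(S,S)-TsDPEN] in HCO2H/Et3N, the reaction type known to give syn alpha-alkoxy beta-hydroxy esters, should give the (2S,3R) hydroxy ester F9. Reduction with LiBH4 would then give 23.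

**Step 14.**
- Most likely failure: acyl transfer in place of alkylation, that is attack of the phenoxide on the imide carbonyl with loss of the auxiliary, or slow alkylation of the hindered phenoxide.
- Fallback: it sets out from 18 and returns at 20. Alkylation with methyl bromoacetate (K2CO3, acetone) would give the methyl aryloxyacetate F10, and saponification (LiOH, THF–H2O) the aryloxyacetic acid F11. Activation as the mixed pivalic anhydride (PivCl, Et3N, THF, −20 °C) and acylation of lithiated (S)-4-benzyloxazolidin-2-one (n-BuLi) would then give 20.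

## Further compounds

F1 | step 7 | methyl (E)-3-[4-(benzyloxy)-3,5-dimethoxyphenyl]prop-2-en-1-yl malonate | COC(=O)CC(=O)OC/C=C/c1cc(OC)c(OCc2ccccc2)c(OC)c1
F2 | step 7 | methyl (E)-3-[4-(benzyloxy)-3,5-dimethoxyphenyl]prop-2-en-1-yl 2-diazomalonate | COC(=O)C(=[N+]=[N-])C(=O)OC/C=C/c1cc(OC)c(OCc2ccccc2)c(OC)c1
F3 | step 7 | methyl 6-exo-[4-(benzyloxy)-3,5-dimethoxyphenyl]-2-oxo-3-oxabicyclo[3.1.0]hexane-1-carboxylate, configured at C5 and C6 as 9 | O=C1OC[C@@H]2[C@@]1(C(=O)OC)[C@H]2c1cc(OC)c(OCc3ccccc3)c(OC)c1
F4 | step 7 | methyl 6-endo-[4-(benzyloxy)-3,5-dimethoxyphenyl]-2-oxo-3,7-dioxabicyclo[3.3.0]octane-1-carboxylate, configured as 11 | O=C1OC[C@@H]2[C@@]1(C(=O)OC)CO[C@@H]2c1cc(OC)c(OCc3ccccc3)c(OC)c1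
F5 | step 11 | potassium [4-(benzyloxy)-3-methoxyphenyl]trifluoroborate | [K+].COc1cc(ccc1OCc1ccccc1)[B-](F)(F)F
F6 | step 15 | ethyl 3-[4-(benzyloxy)-3,5-dimethoxyphenyl]-3-oxopropanoate | CCOC(=O)CC(=O)c1cc(OC)c(OCc2ccccc2)c(OC)c1
F7 | step 15 | ethyl 2-chloro-3-[4-(benzyloxy)-3,5-dimethoxyphenyl]-3-oxopropanoate | CCOC(=O)C(Cl)C(=O)c1cc(OC)c(OCc2ccccc2)c(OC)c1
F8 | step 15 | ethyl 2-(aryloxy)-3-[4-(benzyloxy)-3,5-dimethoxyphenyl]-3-oxopropanoate, aryloxy = phenoxy residue of 18, C8'' epimers | COc1cc([C@@H]2OC[C@@H]3[C@H]2CO[C@@H]3c2cc(OC)c(OC(C(=O)OCC)C(=O)c3cc(OC)c(OCc4ccccc4)c(OC)c3)c(OC)c2)ccc1OCc1ccccc1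
F9 | step 15 | ethyl (2S,3R)-2-(aryloxy)-3-[4-(benzyloxy)-3,5-dimethoxyphenyl]-3-hydroxypropanoate, aryloxy = phenoxy residue of 18 | COc1cc([C@@H]2OC[C@@H]3[C@H]2CO[C@@H]3c2cc(OC)c(O[C@H](C(=O)OCC)[C@H](O)c3cc(OC)c(OCc4ccccc4)c(OC)c3)c(OC)c2)ccc1OCc1ccccc1
F10 | step 14 | methyl (aryloxy)acetate, aryloxy = phenoxy residue of 18 | COc1cc([C@@H]2OC[C@@H]3[C@H]2CO[C@@H]3c2cc(OC)c(OCC(=O)OC)c(OC)c2)ccc1OCc1ccccc1
F11 | step 14 | (aryloxy)acetic acid, aryloxy = phenoxy residue of 18 | COc1cc([C@@H]2OC[C@@H]3[C@H]2CO[C@@H]3c2cc(OC)c(OCC(O)=O)c(OC)c2)ccc1OCc1ccccc1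
A1 | alternative 1 | 2,3-trans-2-[4-(benzyloxy)-3-methoxyphenyl]-3-[(tert-butyldimethylsilyloxy)methyl]-4-[3,5-dimethoxy-4-(triisopropylsilyloxy)benzoyl]tetrahydrofuran, C8' undefined | COc1cc([C@@H]2OCC(C(=O)c3cc(OC)c(O[Si](C(C)C)(C(C)C)C(C)C)c(OC)c3)[C@H]2CO[Si](C)(C)C(C)(C)C)ccc1OCc1ccccc1
A2 | alternative 2 | protected epi-furofuran with guaiacyl O-benzyl and syringyl O-pivaloyl groups, identical with 17 | COc1cc([C@@H]2OC[C@@H]3[C@H]2CO[C@@H]3c2cc(OC)c(OC(=O)C(C)(C)C)c(OC)c2)ccc1OCc1ccccc1
A3 | alternative 3 | endo-syringyl exo-guaiacyl furofuranone (C9' lactone) with syringyl O-triisopropylsilyl and guaiacyl O-benzyl groups | COc1cc([C@@H]2OC(=O)[C@@H]3[C@H]2CO[C@@H]3c2cc(OC)c(O[Si](C(C)C)(C(C)C)C(C)C)c(OC)c2)ccc1OCc1ccccc1
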